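The partner was my lever: the larch and elm runs hold the same starting material charge but different partner charges, and I wanted to know what more partner buys.

| setting | larch | elm | ash |
|---|---|---|---|
| starting material | 0.600 M | 0.600 M | 1.20 M |
| partner | 1.80 M | 2.70 M | 0.590 M |
| time |  |  | 9.5 min |

| larch run: time / min | larch run: [target] / M | elm run: time / min | elm run: [target] / M |
|---|---|---|---|
| 1.4 | 0.068 | 1.4 | 0.076 |
| 2.7 | 0.133 | 2.7 | 0.150 |
| 4.1 | 0.186 | 4.1 | 0.207 |
| 5.4 | 0.240 | 5.4 | 0.256 |
| 6.8 | 0.281 | 6.8 | 0.303 |
| 8.1 | 0.317 | 8.1 | 0.346 |
| 9.5 | 0.355 | 9.5 | 0.373 |

(standard deviation of a reading: 0.003 M)

- Overall: starting material + partner -> target.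
- Constant volume, constant temperature.
- A reading of a species includes what of it is bound.
- "The second partner" is partner.
- An order is taken over about fifteen percent of the charge, up and down.

- the exponent of [partner] in the starting rate at the charge of the larch run (at the point where two percent of the starting material have become target)
- target in the ash run at 9.5 min, as a share of the starting material charged

The readings up to 4.1 min summed to 0.387 M of target in larch and 0.433 M in elm, a ratio read as 1.12 for 1.50 times the partner. I supposed that the rate per starting material climbs as R/(K+R), with R the partner concentration. Taking that ratio as the ratio of the early rates, I got 0.842 M for K, the saturation level, the partner concentration at which that rate stands at half its ceiling. The exponent of partner at a charge R is then K/(K+R), which is 0.319 at the larch charge.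

In ash the partner is the limiting reagent, 0.590 M against 1.20 M of starting material, so target can reach 49.2% of the starting material charged. Treating the larch reading at 4.1 min as first-order loss of starting material gave a rate per starting material of 0.0905 min⁻¹, and K carried that to 0.0547 min⁻¹ at the ash charge, a starting rate of 0.0657 M min⁻¹. I let the partner fall exponentially from that rate, which gave 0.385 M of target at 9.5 min, or 32.1%.

The forecast gave 0.29 and 30%, a share lower than mine, on the view that “This looks like saturation in partner”.

The flask gave an exponent of 0.31 and, in ash, 25.9%.

    starting material ⇌ intermediate, settled at all times (2.660)
    intermediate + partner → target (0.3858 L mol⁻¹ min⁻¹)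
    starting material + partner ⇌ idle substrate-reagent adduct, settled at all times (8.200 L mol⁻¹)

My ash share stood 6.2 percentage points too high, and a power-law fit put ash higher still, at 41.4%. K went once more to the point where target is half of the starting material charged: partner is then 1.50 M in larch and 2.40 M in elm, so K gives the rate of elm over larch as 1.16, and the readings there give 1.1.

(The runs were generated by integration with constants of no real substance; noise was put on by code.)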